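**Retrosynthetic overview**

1. Target 26 ← saponification of ester 25 ← β‑lactone olefination of the C1 ketone in 22 ← O‑demethylation of 21 ← hydrogenation and methanolysis of tricyclic enol lactone 19, which sets C10 by ketonisation.
2. Key disconnection: 19 ← achiral trienyl enol lactone 18 by a chiral‑borate‑templated intramolecular Diels–Alder reaction. Ring A (C4–C5) and ring B (C8–C9) close in one operation and C4, C5, C8, C9 are set; the lactone is the latent C1 ketone plus propanoate chain.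
3. 18 ← aldol condensation of aldehyde 12 with aryl ethyl ketone 15; 12 ← Suzuki coupling of bromo enol lactone 7 with dienylboronate 10; 7 ← glutaric anhydride and a dioxolane Grignard reagent.
4. Ring order: arene bought; lactone ring (step 2); rings A and B together (step 9); lactone ring opened (step 10).
5. Numbering used below: ring A = C1(=CMe2)–C2–C3–C4(H)–C5(CH3)–C10(CH2CH2CO2H); ring B = C4–C5–C6–C7–C8(CH3)–C9(CH3, aroyl); α = face of H‑4, β = face of the C5 methyl.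

BINOL in step 9 means whichever enantiomer delivers the (6aS,7S,8S,10aR) adduct 19; the sense of induction must be established on the first run.

**Route**

Step 1
Reactants: 1 2‑(2‑bromoethyl)‑1,3‑dioxolane; 2 oxane‑2,6‑dione (glutaric anhydride)
Product: 4 7‑(1,3‑dioxolan‑2‑yl)‑5‑oxoheptanoic acid, via [2‑(1,3‑dioxolan‑2‑yl)ethyl]magnesium bromide 3 (not isolated)
Conditions: Mg, THF, 25 °C; add to 2 (1.5 equiv), THF, −78 → −20 °C; cold dilute HCl to pH 4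
Reagents that add atoms: none
Why: Grignard addition to a cyclic anhydride stops at the keto carboxylate, which is not attacked again at low temperature; no stereocentre.

Step 2
Reactants: 4 7‑(1,3‑dioxolan‑2‑yl)‑5‑oxoheptanoic acid
Product: 5 6‑[2‑(1,3‑dioxolan‑2‑yl)ethyl]‑3,4‑dihydro‑2H‑pyran‑2‑one
Conditions: Ac2O, NaOAc (0.2 equiv), 120 °C
Reagents that add atoms: none
Why: enol lactonization of a δ‑keto acid through its mixed anhydride gives the endocyclic six‑membered enol lactone as the thermodynamic isomer, and the base‑buffered medium spares the acetal; no stereocentre.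

Step 3
Reactants: 5 6‑[2‑(1,3‑dioxolan‑2‑yl)ethyl]‑3,4‑dihydro‑2H‑pyran‑2‑one
Product: 7 5‑bromo‑6‑[2‑(1,3‑dioxolan‑2‑yl)ethyl]‑3,4‑dihydro‑2H‑pyran‑2‑one, via trans‑5,6‑dibromo lactone 6 (not isolated)
Conditions: Br2 (1.0 equiv), CH2Cl2, −78 °C; then Et3N, −78 → 0 °C
Reagents that add atoms: bromine, BrBr
Why: bromination–dehydrobromination of the electron‑rich enol‑ester alkene (anti addition, then loss of HBr through the acyloxy‑stabilised cation) gives the 2‑bromo enol ester; no stereocentre is kept.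

Step 4
Reactants: 8 (E)‑but‑2‑enal; 9 1,1‑bis(4,4,5,5‑tetramethyl‑1,3,2‑dioxaborolan‑2‑yl)ethane
Product: 10 2‑[(2Z,4E)‑hexa‑2,4‑dien‑2‑yl]‑4,4,5,5‑tetramethyl‑1,3,2‑dioxaborolane
Conditions: lithium 2,2,6,6‑tetramethylpiperidide (1.1 equiv), THF, 0 °C; then 8, −78 → 20 °C
Reagents that add atoms: none
Why: boron–Wittig olefination, in which the α‑boryl carbanion adds 1,2 to the enal and syn B–O elimination through the less crowded oxaboretanide places the propenyl group trans to the retained boryl group.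

Step 5
Reactants: 7 5‑bromo‑6‑[2‑(1,3‑dioxolan‑2‑yl)ethyl]‑3,4‑dihydro‑2H‑pyran‑2‑one; 10 2‑[(2Z,4E)‑hexa‑2,4‑dien‑2‑yl]‑4,4,5,5‑tetramethyl‑1,3,2‑dioxaborolane
Product: 11 6‑[2‑(1,3‑dioxolan‑2‑yl)ethyl]‑5‑[(2E,4E)‑hexa‑2,4‑dien‑2‑yl]‑3,4‑dihydro‑2H‑pyran‑2‑one
Conditions: Pd(dppf)Cl2 (5 mol %), CsF (3 equiv), 1,4‑dioxane, 70 °C
Reagents that add atoms: none
Why: Suzuki–Miyaura coupling with retention at both alkene carbons gives the (E,E)‑diene with its C5 methyl on the inside; the side chain is still saturated at this stage, so the alkenylpalladium intermediate has no tethered π‑bond to insert into, and anhydrous fluoride spares the enol lactone.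

Step 6
Reactants: 11 6‑[2‑(1,3‑dioxolan‑2‑yl)ethyl]‑5‑[(2E,4E)‑hexa‑2,4‑dien‑2‑yl]‑3,4‑dihydro‑2H‑pyran‑2‑one
Product: 12 3‑{5‑[(2E,4E)‑hexa‑2,4‑dien‑2‑yl]‑2‑oxo‑3,4‑dihydro‑2H‑pyran‑6‑yl}propanal
Conditions: TsOH·H2O (10 mol %), acetone–H2O (20:1), 20 °C
Reagents that add atoms: water, O
Why: acid‑catalysed acetal exchange and hydrolysis is much faster than hydrolysis of the enol ester, so the aldehyde is released with the lactone and triene intact; no stereocentre.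

Step 7
Reactants: 13 4‑methoxy‑2‑methylphenol; 14 propanoic acid
Product: 15 1‑(2‑hydroxy‑5‑methoxy‑3‑methylphenyl)propan‑1‑one
Conditions: BF3·OEt2, 90 °C; then aqueous NaOH/NaOAc work‑up
Reagents that add atoms: none
Why: boron trifluoride‑mediated ortho‑acylation (O‑acylation, then Fries shift within the boron chelate) can only reach the single free position ortho to the hydroxyl, the para position being blocked by methoxy and the other ortho position by methyl.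

Step 8
Reactants: 12 3‑{5‑[(2E,4E)‑hexa‑2,4‑dien‑2‑yl]‑2‑oxo‑3,4‑dihydro‑2H‑pyran‑6‑yl}propanal; 15 1‑(2‑hydroxy‑5‑methoxy‑3‑methylphenyl)propan‑1‑one
Product: 18 6‑[(3E)‑5‑(2‑hydroxy‑5‑methoxy‑3‑methylphenyl)‑4‑methyl‑5‑oxopent‑3‑en‑1‑yl]‑5‑[(2E,4E)‑hexa‑2,4‑dien‑2‑yl]‑3,4‑dihydro‑2H‑pyran‑2‑one, via aldol adduct 16 (not isolated), via aldol mesylate 17 (not isolated)
Conditions: 15, LiN(iPr)2 (2.1 equiv), THF, −78 °C; 12; MsCl (1.1 equiv), −78 °C; Et3N, −78 → 20 °C; NH4Cl (aq)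
Reagents that add atoms: none
Why: aldol condensation in one flask, in which the phenoxide–enolate dianion adds to the aldehyde faster than to the enol lactone, the aldolate oxygen is sulfonylated in preference to the chelated and flanked phenoxide, and E1cB elimination gives the more stable (E)‑2‑methyl enone with the ortho‑hydroxyl free.

Step 9
Reactants: 18 6‑[(3E)‑5‑(2‑hydroxy‑5‑methoxy‑3‑methylphenyl)‑4‑methyl‑5‑oxopent‑3‑en‑1‑yl]‑5‑[(2E,4E)‑hexa‑2,4‑dien‑2‑yl]‑3,4‑dihydro‑2H‑pyran‑2‑one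
Product: 19 (6aS,7S,8S,10aR)‑7‑(2‑hydroxy‑5‑methoxy‑3‑methylbenzoyl)‑7,8,10a‑trimethyl‑1,2,5,6,6a,7,8,10a‑octahydro‑3H‑benzo[f]chromen‑3‑one
Conditions: B(OPh)3 (20 mol %), BINOL (24 mol %, antipode giving adduct 19), 4 Å molecular sieves, PhCF3, 25 → 40 °C; pH 7 buffer
Reagents that add atoms: none
Why: Proposed new method: the chiral binaphthol borate binds the 2‑hydroxyaryl ketone as a six‑membered chelate, which lowers the enone LUMO and shields one face, so the (E)‑dienophile adds endo (aroyl under the diene, tether outside) to the (E,E)‑diene whose tether is held by the enol lactone, closing ring A (C4–C5) and ring B (C8–C9) together and fixing C4, C5, C8 and C9 (trans ring fusion, C8 methyl cis to the aroyl group, two quaternary centres); closest known reaction types are the chiral‑borate‑promoted intermolecular Diels–Alder reaction of 2′‑hydroxychalcones and the intramolecular Diels–Alder reaction of 1,7,9‑decatrienones to trans‑decalins.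

Step 10
Reactants: 19 (6aS,7S,8S,10aR)‑7‑(2‑hydroxy‑5‑methoxy‑3‑methylbenzoyl)‑7,8,10a‑trimethyl‑1,2,5,6,6a,7,8,10a‑octahydro‑3H‑benzo[f]chromen‑3‑one
Product: 21 methyl 3‑[(1S,4aS,5S,6S,8aR)‑5‑(2‑hydroxy‑5‑methoxy‑3‑methylbenzoyl)‑5,6,8a‑trimethyl‑2‑oxodecahydronaphthalen‑1‑yl]propanoate, via hydrogenated enol lactone 20 (not isolated)
Conditions: H2 (1 atm), 10 % Pd/C, EtOAc, 20 °C; filter; K2CO3 (0.2 equiv), MeOH, 0 °C, 30 min; AcOH
Reagents that add atoms: methanol, CO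
Why: catalytic hydrogenation saturates only the cis‑disubstituted C6=C7 bond (the tetrasubstituted enol‑lactone alkene is inert), then base‑catalysed methanolysis of the enol lactone releases the C1 enolate, which is protonated at C10 axially on the α face, anti to the C5 methyl, so the propanoate chain ends up β and equatorial.

Step 11
Reactants: 21 methyl 3‑[(1S,4aS,5S,6S,8aR)‑5‑(2‑hydroxy‑5‑methoxy‑3‑methylbenzoyl)‑5,6,8a‑trimethyl‑2‑oxodecahydronaphthalen‑1‑yl]propanoate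
Product: 22 methyl 3‑[(1S,4aS,5S,6S,8aR)‑5‑(2,5‑dihydroxy‑3‑methylbenzoyl)‑5,6,8a‑trimethyl‑2‑oxodecahydronaphthalen‑1‑yl]propanoate
Conditions: BBr3 (4 equiv), CH2Cl2, −78 → 0 °C; MeOH, 0 → 20 °C
Reagents that add atoms: none
Why: Lewis‑acid cleavage of the aryl methyl ether is done here because no alkene is present yet, and the methanol quench destroys the borates and re‑esterifies any acid formed; the stereocentres are not touched.

Step 12
Reactants: 22 methyl 3‑[(1S,4aS,5S,6S,8aR)‑5‑(2,5‑dihydroxy‑3‑methylbenzoyl)‑5,6,8a‑trimethyl‑2‑oxodecahydronaphthalen‑1‑yl]propanoate; 23 phenyl 2‑methylpropanoate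
Product: 25 methyl 3‑[(1S,4aS,5S,6S,8aS)‑5‑(2,5‑dihydroxy‑3‑methylbenzoyl)‑5,6,8a‑trimethyl‑2‑(propan‑2‑ylidene)decahydronaphthalen‑1‑yl]propanoate, via spiro β‑lactone 24 (not isolated)
Conditions: 23 (4 equiv), LiN(iPr)2 (4 equiv), THF, −78 °C; add 22; −78 → 0 °C; NH4Cl (aq); crude in DMF, 150 °C
Reagents that add atoms: none
Why: β‑lactone olefin synthesis, in which the phenyl ester enolate (two equivalents are spent on the phenols) adds to the C1 ketone rather than to the chelated, neopentyl aryl ketone, the aldolate closes to the β‑lactone with loss of phenoxide, and thermal [2+2] cycloreversion loses CO2 to place the tetrasubstituted alkene regiospecifically at C1; any enolisation toward C10 returns the same equatorial, more stable epimer.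

Step 13
Reactants: 25 methyl 3‑[(1S,4aS,5S,6S,8aS)‑5‑(2,5‑dihydroxy‑3‑methylbenzoyl)‑5,6,8a‑trimethyl‑2‑(propan‑2‑ylidene)decahydronaphthalen‑1‑yl]propanoate
Product: 26 3‑[(1S,4aS,5S,6S,8aS)‑5‑(2,5‑dihydroxy‑3‑methylbenzoyl)‑5,6,8a‑trimethyl‑2‑(propan‑2‑ylidene)decahydronaphthalen‑1‑yl]propanoic acid
Conditions: LiOH·H2O, THF–H2O (degassed), 20 °C; 1 M HCl to pH 3
Reagents that add atoms: lithium hydroxide, [Li+].[OH-]
Why: saponification of the unhindered methyl ester under oxygen‑free conditions leaves the hindered aryl ketone, the alkene and all five stereocentres unchanged.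

**Compound list**

1 | 2‑(2‑bromoethyl)‑1,3‑dioxolane | BrCCC1OCCO1 | starting material
2 | oxane‑2,6‑dione (glutaric anhydride) | O=C1CCCC(=O)O1 | starting material
3 | [2‑(1,3‑dioxolan‑2‑yl)ethyl]magnesium bromide | Br[Mg]CCC1OCCO1 | intermediate
4 | 7‑(1,3‑dioxolan‑2‑yl)‑5‑oxoheptanoic acid | O=C(O)CCCC(=O)CCC1OCCO1 | intermediate
5 | 6‑[2‑(1,3‑dioxolan‑2‑yl)ethyl]‑3,4‑dihydro‑2H‑pyran‑2‑one | O=C1CCC=C(CCC2OCCO2)O1 | intermediate
6 | trans‑5,6‑dibromo‑6‑[2‑(1,3‑dioxolan‑2‑yl)ethyl]oxan‑2‑one (racemic, one enantiomer written) | O=C1CC[C@@H](Br)[C@@](Br)(CCC2OCCO2)O1 | intermediate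
7 | 5‑bromo‑6‑[2‑(1,3‑dioxolan‑2‑yl)ethyl]‑3,4‑dihydro‑2H‑pyran‑2‑one | O=C1CCC(Br)=C(CCC2OCCO2)O1 | intermediate
8 | (E)‑but‑2‑enal | C/C=C/C=O | starting material
9 | 1,1‑bis(4,4,5,5‑tetramethyl‑1,3,2‑dioxaborolan‑2‑yl)ethane | CC(B1OC(C)(C)C(C)(C)O1)B1OC(C)(C)C(C)(C)O1 | starting material
10 | 2‑[(2Z,4E)‑hexa‑2,4‑dien‑2‑yl]‑4,4,5,5‑tetramethyl‑1,3,2‑dioxaborolane | C/C=C/C=C(\C)B1OC(C)(C)C(C)(C)O1 | intermediate
11 | 6‑[2‑(1,3‑dioxolan‑2‑yl)ethyl]‑5‑[(2E,4E)‑hexa‑2,4‑dien‑2‑yl]‑3,4‑dihydro‑2H‑pyran‑2‑one | C/C=C/C=C(\C)C1=C(CCC2OCCO2)OC(=O)CC1 | intermediate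
12 | 3‑{5‑[(2E,4E)‑hexa‑2,4‑dien‑2‑yl]‑2‑oxo‑3,4‑dihydro‑2H‑pyran‑6‑yl}propanal | C/C=C/C=C(\C)C1=C(CCC=O)OC(=O)CC1 | intermediate
13 | 4‑methoxy‑2‑methylphenol | COc1ccc(O)c(C)c1 | starting material
14 | propanoic acid | CCC(=O)O | starting material
15 | 1‑(2‑hydroxy‑5‑methoxy‑3‑methylphenyl)propan‑1‑one | CCC(=O)c1cc(OC)cc(C)c1O | intermediate
16 | 6‑[3‑hydroxy‑5‑(2‑hydroxy‑5‑methoxy‑3‑methylphenyl)‑4‑methyl‑5‑oxopentyl]‑5‑[(2E,4E)‑hexa‑2,4‑dien‑2‑yl]‑3,4‑dihydro‑2H‑pyran‑2‑one (racemic diastereomer mixture) | C/C=C/C=C(\C)C1=C(CCC(O)C(C)C(=O)c2cc(OC)cc(C)c2O)OC(=O)CC1 | intermediate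
17 | 3‑O‑methanesulfonate of 16 (racemic diastereomer mixture) | C/C=C/C=C(\C)C1=C(CCC(OS(C)(=O)=O)C(C)C(=O)c2cc(OC)cc(C)c2O)OC(=O)CC1 | intermediate
18 | 6‑[(3E)‑5‑(2‑hydroxy‑5‑methoxy‑3‑methylphenyl)‑4‑methyl‑5‑oxopent‑3‑en‑1‑yl]‑5‑[(2E,4E)‑hexa‑2,4‑dien‑2‑yl]‑3,4‑dihydro‑2H‑pyran‑2‑one | C/C=C/C=C(\C)C1=C(CC/C=C(\C)C(=O)c2cc(OC)cc(C)c2O)OC(=O)CC1 | intermediate
19 | (6aS,7S,8S,10aR)‑7‑(2‑hydroxy‑5‑methoxy‑3‑methylbenzoyl)‑7,8,10a‑trimethyl‑1,2,5,6,6a,7,8,10a‑octahydro‑3H‑benzo[f]chromen‑3‑one (4α‑H, 5β‑CH3, 8α‑CH3, 9β‑CH3) | O=C1CCC2=C(O1)CC[C@H]3[C@@]2(C)C=C[C@H](C)[C@]3(C)C(=O)c1cc(OC)cc(C)c1O | intermediate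
20 | (6aS,7S,8S,10aR)‑7‑(2‑hydroxy‑5‑methoxy‑3‑methylbenzoyl)‑7,8,10a‑trimethyl‑1,2,5,6,6a,7,8,9,10,10a‑decahydro‑3H‑benzo[f]chromen‑3‑one | O=C1CCC2=C(O1)CC[C@H]3[C@@]2(C)CC[C@H](C)[C@]3(C)C(=O)c1cc(OC)cc(C)c1O | intermediate
21 | methyl 3‑[(1S,4aS,5S,6S,8aR)‑5‑(2‑hydroxy‑5‑methoxy‑3‑methylbenzoyl)‑5,6,8a‑trimethyl‑2‑oxodecahydronaphthalen‑1‑yl]propanoate | O=C1CC[C@H]2[C@@](C)(CC[C@H](C)[C@]2(C)C(=O)c2cc(OC)cc(C)c2O)[C@@H]1CCC(=O)OC | intermediate
22 | methyl 3‑[(1S,4aS,5S,6S,8aR)‑5‑(2,5‑dihydroxy‑3‑methylbenzoyl)‑5,6,8a‑trimethyl‑2‑oxodecahydronaphthalen‑1‑yl]propanoate | O=C1CC[C@H]2[C@@](C)(CC[C@H](C)[C@]2(C)C(=O)c2cc(O)cc(C)c2O)[C@@H]1CCC(=O)OC | intermediate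
23 | phenyl 2‑methylpropanoate | CC(C)C(=O)Oc1ccccc1 | starting material
24 | spiro β‑lactone of 22: 3,3‑dimethyloxetan‑2‑one spiro‑fused at C1 (both C1 epimers; other centres as in 22) | CC1(C)C(=O)OC12CC[C@H]3[C@@](C)(CC[C@H](C)[C@]3(C)C(=O)c3cc(O)cc(C)c3O)[C@@H]2CCC(=O)OC | intermediate
25 | methyl 3‑[(1S,4aS,5S,6S,8aS)‑5‑(2,5‑dihydroxy‑3‑methylbenzoyl)‑5,6,8a‑trimethyl‑2‑(propan‑2‑ylidene)decahydronaphthalen‑1‑yl]propanoate | CC(C)=C1CC[C@H]2[C@@](C)(CC[C@H](C)[C@]2(C)C(=O)c2cc(O)cc(C)c2O)[C@@H]1CCC(=O)OC | intermediate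
26 | 3‑[(1S,4aS,5S,6S,8aS)‑5‑(2,5‑dihydroxy‑3‑methylbenzoyl)‑5,6,8a‑trimethyl‑2‑(propan‑2‑ylidene)decahydronaphthalen‑1‑yl]propanoic acid | CC(C)=C1CC[C@H]2[C@@](C)(CC[C@H](C)[C@]2(C)C(=O)c2cc(O)cc(C)c2O)[C@@H]1CCC(=O)O | target

**Step count and risks**

Total step count: 13. Longest linear sequence: 11 steps (1, 2, 3, 5, 6, 8, 9, 10, 11, 12, 13).

Most likely to fail, step 9: the diene carries an inside methyl and both new bonds end at quaternary carbons, so the borate‑activated cycloaddition may be slow, poorly endo‑selective or poorly enantioselective. Fallback, setting out from 18 and coming back at 19: heat 18 in toluene at 130 °C with 2,6‑di‑tert‑butyl‑4‑methylphenol, so that the uncatalysed intramolecular Diels–Alder reaction gives the racemate, in which 19 is accompanied by its mirror image (6aR,7R,8R,10aS)‑7‑(2‑hydroxy‑5‑methoxy‑3‑methylbenzoyl)‑7,8,10a‑trimethyl‑1,2,5,6,6a,7,8,10a‑octahydro‑3H‑benzo[f]chromen‑3‑one F1 in equal amount. Preparative chromatography on a cellulose tris(3,5‑dimethylphenylcarbamate) phase removes F1 from the mixture, and 19 enters step 10.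

Second, step 12: the C1 ketone is flanked by the C10 stereocentre and may enolise or undergo retro‑aldol cleavage instead of giving the β‑lactone. Fallback, setting out from 22 and coming back at 25: add isopropenylmagnesium bromide with CeCl3 (excess, THF, −78 °C) to the C1 ketone to give methyl 3‑[(1S,4aS,5S,6S,8aR)‑5‑(2,5‑dihydroxy‑3‑methylbenzoyl)‑2‑hydroxy‑5,6,8a‑trimethyl‑2‑(prop‑1‑en‑2‑yl)decahydronaphthalen‑1‑yl]propanoate F2 as a mixture of carbinol epimers. SOCl2 and pyridine in Et2O at −20 °C then convert F2 by allylic transposition into methyl 3‑[(1S,4aS,5S,6S,8aS)‑2‑(1‑chloropropan‑2‑ylidene)‑5‑(2,5‑dihydroxy‑3‑methylbenzoyl)‑5,6,8a‑trimethyldecahydronaphthalen‑1‑yl]propanoate F3 as an E/Z mixture. Bu3SnH with catalytic AIBN (benzene, 80 °C) removes the chlorine from F3 with hydrogen delivery to the primary allyl terminus and gives 25.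

Third, step 8: the free phenol may be sulfonylated, or the product may close to a chromanone under base. Fallback, setting out from 15 and 12 and coming back at 18: brominate 15 with CuBr2 (EtOAc–CHCl3, reflux) to racemic 2‑bromo‑1‑(2‑hydroxy‑5‑methoxy‑3‑methylphenyl)propan‑1‑one F4 at the ethyl ketone α‑carbon. Treatment of F4 with PPh3 in toluene gives [1‑(2‑hydroxy‑5‑methoxy‑3‑methylphenyl)‑1‑oxopropan‑2‑yl]triphenylphosphonium bromide F5 as a salt. Aqueous NaOH/CH2Cl2 converts F5 into the stabilised ylide 1‑(2‑hydroxy‑5‑methoxy‑3‑methylphenyl)‑2‑(triphenyl‑λ5‑phosphanylidene)propan‑1‑one F6 in the organic layer. Wittig reaction of F6 with aldehyde 12 (toluene, 70 °C) gives the (E)‑enone 18 under neutral conditions.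

Further compounds
F1 | step 9 | (6aR,7R,8R,10aS)‑7‑(2‑hydroxy‑5‑methoxy‑3‑methylbenzoyl)‑7,8,10a‑trimethyl‑1,2,5,6,6a,7,8,10a‑octahydro‑3H‑benzo[f]chromen‑3‑one | O=C1CCC2=C(O1)CC[C@@H]3[C@]2(C)C=C[C@@H](C)[C@@]3(C)C(=O)c1cc(OC)cc(C)c1O
F2 | step 12 | methyl 3‑[(1S,4aS,5S,6S,8aR)‑5‑(2,5‑dihydroxy‑3‑methylbenzoyl)‑2‑hydroxy‑5,6,8a‑trimethyl‑2‑(prop‑1‑en‑2‑yl)decahydronaphthalen‑1‑yl]propanoate (both carbinol epimers) | C=C(C)C1(O)CC[C@H]2[C@@](C)(CC[C@H](C)[C@]2(C)C(=O)c2cc(O)cc(C)c2O)[C@@H]1CCC(=O)OC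
F3 | step 12 | methyl 3‑[(1S,4aS,5S,6S,8aS)‑2‑(1‑chloropropan‑2‑ylidene)‑5‑(2,5‑dihydroxy‑3‑methylbenzoyl)‑5,6,8a‑trimethyldecahydronaphthalen‑1‑yl]propanoate (E/Z mixture) | ClCC(C)=C1CC[C@H]2[C@@](C)(CC[C@H](C)[C@]2(C)C(=O)c2cc(O)cc(C)c2O)[C@@H]1CCC(=O)OC
F4 | step 8 | 2‑bromo‑1‑(2‑hydroxy‑5‑methoxy‑3‑methylphenyl)propan‑1‑one (racemic) | CC(Br)C(=O)c1cc(OC)cc(C)c1O
F5 | step 8 | [1‑(2‑hydroxy‑5‑methoxy‑3‑methylphenyl)‑1‑oxopropan‑2‑yl]triphenylphosphonium bromide | CC(C(=O)c1cc(OC)cc(C)c1O)[P+](c1ccccc1)(c1ccccc1)c1ccccc1.[Br-]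
F6 | step 8 | 1‑(2‑hydroxy‑5‑methoxy‑3‑methylphenyl)‑2‑(triphenyl‑λ5‑phosphanylidene)propan‑1‑one | CC(=P(c1ccccc1)(c1ccccc1)c1ccccc1)C(=O)c1cc(OC)cc(C)c1O
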